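## Retrosynthetic overview

1. The target is the (2S)-flavanone. It is traced back to its tris-MOM ether, and that to flavone 21 by enantioselective copper hydride reduction of C2=C3, which sets C2.
2. The strategy rests on ring C: O1 and C4a of ring A are bridged by C4–C3–C2, and C4 is a lone carbonyl carbon. Cutting C4a–C4, C4–C3 and O1–C2 leaves an ortho-iodophenol (ring A), carbon monoxide and a ring B arylacetylene.
3. Iodophenol 7 comes from phloroglucinol: bis-MOM ether, ortho-iodination, then O-allylation, Claisen shift and cross-metathesis to place the prenyl group next to the free hydroxyl.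
4. Alkyne 18 comes from 4-hydroxyphenylacetonitrile: MOM ether, gem-dimethylation, nitrile to aldehyde to vinyl, ortho-formylation, one-carbon homologation.
5. Rings A and B are bought as arenes; ring C is the only ring formed (step 12).

Key step: step 12

Remarks on the chemistry (assumptions):
- Flavonoid numbering is used (O1, C2, C3, C4, C4a, C5–C8, C8a; ring B primed).
- (S)-DTBM-SEGPHOS is assumed to deliver hydride to the face of C2 that gives the (2S)-flavanone, by analogy with the sense known for β-substituted cyclic enones. If the opposite sense holds, the (R)-ligand is used with no other change.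
- The iodination in step 2 is assumed to go ortho to the free hydroxyl (statistics and sterics); this has not been verified for the bis-MOM ether.

## Route

Step 1
Reactants: 1 phloroglucinol
Product: 3 3,5-bis(methoxymethoxy)phenol, via 5-(methoxymethoxy)benzene-1,3-diol 2 (not isolated)
Conditions: MOMCl (2.0 equiv), i-Pr2NEt (2.2 equiv), DMF/CH2Cl2, 0 °C to rt
Reagents that add atoms: chloromethyl methyl ether, COCCl
Why: Williamson-type O-alkylation of the phenols by the reactive chloromethyl ether; the triol is threefold symmetric, so only the degree of alkylation has to be controlled by stoichiometry, and the bis-ether is separated from mono- and tris-ether by chromatography.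

Step 2
Reactants: 3 3,5-bis(methoxymethoxy)phenol
Product: 4 2-iodo-3,5-bis(methoxymethoxy)phenol
Conditions: I2 (1.0 equiv), NaHCO3, THF/H2O, 0 °C
Reagents that add atoms: iodine, II
Why: Electrophilic aromatic iodination under bicarbonate buffering, expected ortho to the free hydroxyl because there are two equivalent ortho sites flanked by the small OH whereas C4 lies between two MOM ethers; one equivalent of iodine at 0 °C should limit di-iodination, any 4-iodo isomer is removed by chromatography, and no alkene is present yet that could undergo iodoetherification.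

Step 3
Reactants: 4 2-iodo-3,5-bis(methoxymethoxy)phenol
Product: 5 1-(allyloxy)-2-iodo-3,5-bis(methoxymethoxy)benzene
Conditions: allyl bromide, K2CO3, acetone, reflux
Reagents that add atoms: allyl bromide, C=CCBr
Why: Williamson ether synthesis on the acidic ortho-iodophenol with a reactive allylic halide; the MOM ethers and the aryl iodide are inert to carbonate.

Step 4
Reactants: 5 1-(allyloxy)-2-iodo-3,5-bis(methoxymethoxy)benzene
Product: 6 2-allyl-6-iodo-3,5-bis(methoxymethoxy)phenol
Conditions: PhNEt2, 190 °C, argon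
Reagents that add atoms: none
Why: Aromatic Claisen rearrangement, in which the [3,3] shift can only deliver the allyl group to the single unsubstituted ortho carbon (the other bears iodine) and rearomatisation releases exactly the hydroxyl that later becomes O1; neutral thermolysis in an amine solvent should spare the MOM ethers and the aryl iodide.

Step 5
Reactants: 6 2-allyl-6-iodo-3,5-bis(methoxymethoxy)phenol
Product: 7 2-iodo-3,5-bis(methoxymethoxy)-6-(3-methylbut-2-enyl)phenol
Conditions: RuCl2(=CHPh)(H2IMes)(PCy3) (second-generation Grubbs catalyst, 5 mol%), 2-methyl-2-butene (large excess), CH2Cl2, 35 °C, sealed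
Reagents that add atoms: 2-methyl-2-butene, CC=C(C)C
Why: Olefin cross-metathesis of the terminal allyl arene with excess 2-methyl-2-butene exchanges =CH2 for =CMe2 with loss of propene, a standard allyl-to-prenyl conversion that tolerates free phenols, aryl iodides and acetals.

Step 6
Reactants: 8 4-hydroxyphenylacetonitrile
Product: 9 [4-(methoxymethoxy)phenyl]acetonitrile
Conditions: MOMCl, i-Pr2NEt, CH2Cl2, 0 °C to rt
Reagents that add atoms: chloromethyl methyl ether, COCCl
Why: Williamson-type O-alkylation; the phenol is far more acidic than the benzylic nitrile CH2, so an amine base gives the MOM ether only.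

Step 7
Reactants: 9 [4-(methoxymethoxy)phenyl]acetonitrile
Product: 11 2-[4-(methoxymethoxy)phenyl]-2-methylpropanenitrile, via monomethyl nitrile 10 (not isolated)
Conditions: NaH (2.5 equiv), MeI (3 equiv), THF, 0 °C to rt
Reagents that add atoms: iodomethane, CI
Why: Double α-alkylation of the stabilised arylacetonitrile anion, which stops cleanly at the quaternary carbon because no acidic hydrogen remains.

Step 8
Reactants: 11 2-[4-(methoxymethoxy)phenyl]-2-methylpropanenitrile
Product: 13 2-[4-(methoxymethoxy)phenyl]-2-methylpropanal, via N-aluminated aldimine 12 (not isolated)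
Conditions: i-Bu2AlH (1.3 equiv), toluene, −78 to 0 °C; then cold 1 M aq. HCl, brief
Reagents that add atoms: water, O
Why: Partial reduction of a nitrile by i-Bu2AlH stops at the N-aluminated aldimine, which is hydrolysed on brief cold acidic work-up to the non-enolisable aldehyde without harm to the aryl MOM ether.

Step 9
Reactants: 13 2-[4-(methoxymethoxy)phenyl]-2-methylpropanal
Product: 14 1-(methoxymethoxy)-4-(2-methylbut-3-en-2-yl)benzene
Conditions: Ph3PCH3Br, KOt-Bu, THF, 0 °C to rt
Reagents that add atoms: methyltriphenylphosphonium bromide, C[P+](c1ccccc1)(c1ccccc1)c1ccccc1.[Br-]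
Why: Wittig methylenation of a hindered aldehyde that cannot enolise, giving the 1,1-dimethylallyl group.

Step 10
Reactants: 14 1-(methoxymethoxy)-4-(2-methylbut-3-en-2-yl)benzene
Product: 17 2-(methoxymethoxy)-5-(2-methylbut-3-en-2-yl)benzaldehyde, via ortho-aryllithium 15 (not isolated), via lithium hemiaminal alkoxide 16 (not isolated)
Conditions: s-BuLi, TMEDA, THF, −78 °C; DMF, −78 °C to rt; aq. NH4Cl
Reagents that add atoms: N,N-dimethylformamide, CN(C)C=O
Why: Directed ortho-metalation by the MOM ether (the two ortho positions are equivalent and the quaternary side chain has no benzylic or allylic hydrogen) followed by formylation of the aryllithium with DMF.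

Step 11
Reactants: 17 2-(methoxymethoxy)-5-(2-methylbut-3-en-2-yl)benzaldehyde
Product: 18 2-ethynyl-1-(methoxymethoxy)-4-(2-methylbut-3-en-2-yl)benzene
Conditions: dimethyl (1-diazo-2-oxopropyl)phosphonate, K2CO3, MeOH, rt
Reagents that add atoms: dimethyl (1-diazo-2-oxopropyl)phosphonate, COP(=O)(OC)C(=[N+]=[N-])C(C)=O
Why: Seyferth–Gilbert homologation in its Ohira–Bestmann form converts the non-enolisable aryl aldehyde to the terminal alkyne under mild carbonate conditions that the MOM ether and the vinyl group tolerate.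

Step 12
Reactants: 7 2-iodo-3,5-bis(methoxymethoxy)-6-(3-methylbut-2-enyl)phenol; 18 2-ethynyl-1-(methoxymethoxy)-4-(2-methylbut-3-en-2-yl)benzene
Product: 21 5,7-bis(methoxymethoxy)-2-[2-(methoxymethoxy)-5-(2-methylbut-3-en-2-yl)phenyl]-8-(3-methylbut-2-enyl)-4H-chromen-4-one, via ynone 19 (not isolated), via enaminone 20 (not isolated)
Conditions: PdCl2(PPh3)2 (5 mol%), Et2NH (degassed, solvent), CO (10 bar), 90 °C, no copper salt
Reagents that add atoms: carbon monoxide, [C-]#[O+]
Why: Zerovalent palladium, formed in situ from PdCl2(PPh3)2, inserts into the C4a–I bond of 7, CO insertion gives an aroylpalladium iodide, and amine-assisted transfer of the acetylide of 18 followed by reductive elimination gives ynone 19 (bonds C4a–C4 and C4–C3). Diethylamine then adds to C2 of 19 to give enaminone 20, and the one free hydroxyl of ring A displaces the amine at C2 in a 6-endo addition–elimination that closes ring C as the 4-pyranone (bond O1–C2). The closest known reaction type is the palladium-catalysed carbonylative annulation of ortho-iodophenols with terminal arylacetylenes in secondary amines, which gives flavones directly. No stereocentre is formed. Carbonylation must come before alkynylation, and this is secured by CO pressure, the absence of a copper co-catalyst and the doubly ortho-substituted arylpalladium, for which CO insertion should be fast relative to the crowded direct coupling that would lead to a benzofuran. The 6-endo mode is secured over 5-exo closure to an aurone because closure runs through amine adduct 20, and the regiochemistry of ring C is fixed because the C5 oxygen is capped as a MOM ether and only the hydroxyl at C8a is free.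

Step 13
Reactants: 21 5,7-bis(methoxymethoxy)-2-[2-(methoxymethoxy)-5-(2-methylbut-3-en-2-yl)phenyl]-8-(3-methylbut-2-enyl)-4H-chromen-4-one
Product: 23 (2S)-5,7-bis(methoxymethoxy)-2-[2-(methoxymethoxy)-5-(2-methylbut-3-en-2-yl)phenyl]-8-(3-methylbut-2-enyl)-2,3-dihydro-4H-chromen-4-one, via silyl enol ether 22 (not isolated)
Conditions: Cu(OAc)2·H2O (5 mol%), (S)-DTBM-SEGPHOS (5.5 mol%), MeSiH(OEt)2 (3 equiv), toluene, 0 °C to rt; then 0.5 M aq. citric acid, THF, 0 °C
Reagents that add atoms: none
Why: Asymmetric conjugate reduction (1,4-hydrosilylation) by a bisphosphine-ligated copper hydride, a known reaction of chromones and β,β-disubstituted enones, in which the chiral ligand on copper selects the face of C2=C3 for hydride delivery to C2 and so sets the (2S) centre; the copper enolate is trapped as silyl enol ether 22, which protects the ketone from 1,2-reduction and from base-induced ring opening until the buffered hydrolysis, and the isolated alkenes should react far more slowly than the enone.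

Step 14
Reactants: 23 (2S)-5,7-bis(methoxymethoxy)-2-[2-(methoxymethoxy)-5-(2-methylbut-3-en-2-yl)phenyl]-8-(3-methylbut-2-enyl)-2,3-dihydro-4H-chromen-4-one
Product: 24 (2S)-5,7-dihydroxy-2-[2-hydroxy-5-(2-methylbut-3-en-2-yl)phenyl]-8-(3-methylbut-2-enyl)-2,3-dihydro-4H-chromen-4-one
Conditions: HCl (1.25 M in MeOH), 35 °C, monitored and stopped at full conversion
Reagents that add atoms: none
Why: Acid-catalysed transacetalisation to methanol releases the three phenols (the C5 ether next to the carbonyl first), and the low temperature and short exposure are chosen to avoid addition of the C7 hydroxyl to the prenyl double bond and epimerisation at C2.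

## Compound list

1 | phloroglucinol | Oc1cc(O)cc(O)c1 | starting material
2 | 5-(methoxymethoxy)benzene-1,3-diol | COCOc1cc(O)cc(O)c1 | intermediate
3 | 3,5-bis(methoxymethoxy)phenol | COCOc1cc(O)cc(OCOC)c1 | intermediate
4 | 2-iodo-3,5-bis(methoxymethoxy)phenol | Oc1cc(OCOC)cc(OCOC)c1I | intermediate
5 | 1-(allyloxy)-2-iodo-3,5-bis(methoxymethoxy)benzene | C=CCOc1cc(OCOC)cc(OCOC)c1I | intermediate
6 | 2-allyl-6-iodo-3,5-bis(methoxymethoxy)phenol | Oc1c(I)c(OCOC)cc(OCOC)c1CC=C | intermediate
7 | 2-iodo-3,5-bis(methoxymethoxy)-6-(3-methylbut-2-enyl)phenol | Oc1c(I)c(OCOC)cc(OCOC)c1CC=C(C)C | intermediate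
8 | 4-hydroxyphenylacetonitrile | N#CCc1ccc(O)cc1 | starting material
9 | [4-(methoxymethoxy)phenyl]acetonitrile | N#CCc1ccc(OCOC)cc1 | intermediate
10 | 2-[4-(methoxymethoxy)phenyl]propanenitrile (racemic) | N#CC(C)c1ccc(OCOC)cc1 | intermediate
11 | 2-[4-(methoxymethoxy)phenyl]-2-methylpropanenitrile | N#CC(C)(C)c1ccc(OCOC)cc1 | intermediate
12 | N-(diisobutylaluminio)aldimine of aldehyde 13 | CC(C)C[Al](CC(C)C)N=CC(C)(C)c1ccc(OCOC)cc1 | intermediate
13 | 2-[4-(methoxymethoxy)phenyl]-2-methylpropanal | O=CC(C)(C)c1ccc(OCOC)cc1 | intermediate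
14 | 1-(methoxymethoxy)-4-(2-methylbut-3-en-2-yl)benzene | C=CC(C)(C)c1ccc(OCOC)cc1 | intermediate
15 | [2-(methoxymethoxy)-5-(2-methylbut-3-en-2-yl)phenyl]lithium | [Li]c1cc(C(C)(C)C=C)ccc1OCOC | intermediate
16 | lithium (dimethylamino)[2-(methoxymethoxy)-5-(2-methylbut-3-en-2-yl)phenyl]methanolate (racemic) | [Li]OC(N(C)C)c1cc(C(C)(C)C=C)ccc1OCOC | intermediate
17 | 2-(methoxymethoxy)-5-(2-methylbut-3-en-2-yl)benzaldehyde | O=Cc1cc(C(C)(C)C=C)ccc1OCOC | intermediate
18 | 2-ethynyl-1-(methoxymethoxy)-4-(2-methylbut-3-en-2-yl)benzene | C#Cc1cc(C(C)(C)C=C)ccc1OCOC | intermediate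
19 | 1-[2-hydroxy-4,6-bis(methoxymethoxy)-3-(3-methylbut-2-enyl)phenyl]-3-[2-(methoxymethoxy)-5-(2-methylbut-3-en-2-yl)phenyl]prop-2-yn-1-one | C=CC(C)(C)c1ccc(OCOC)c(C#CC(=O)c2c(O)c(CC=C(C)C)c(OCOC)cc2OCOC)c1 | intermediate
20 | (E)-3-(diethylamino)-1-[2-hydroxy-4,6-bis(methoxymethoxy)-3-(3-methylbut-2-enyl)phenyl]-3-[2-(methoxymethoxy)-5-(2-methylbut-3-en-2-yl)phenyl]prop-2-en-1-one (either alkene geometry converges on 21) | CCN(CC)/C(c1cc(C(C)(C)C=C)ccc1OCOC)=C/C(=O)c1c(O)c(CC=C(C)C)c(OCOC)cc1OCOC | intermediate
21 | 5,7-bis(methoxymethoxy)-2-[2-(methoxymethoxy)-5-(2-methylbut-3-en-2-yl)phenyl]-8-(3-methylbut-2-enyl)-4H-chromen-4-one | C=CC(C)(C)c1ccc(OCOC)c(-c2cc(=O)c3c(OCOC)cc(OCOC)c(CC=C(C)C)c3o2)c1 | intermediate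
22 | (2S)-4-{[diethoxy(methyl)silyl]oxy}-5,7-bis(methoxymethoxy)-2-[2-(methoxymethoxy)-5-(2-methylbut-3-en-2-yl)phenyl]-8-(3-methylbut-2-enyl)-2H-chromene | C=CC(C)(C)c1ccc(OCOC)c([C@@H]2C=C(O[Si](C)(OCC)OCC)c3c(OCOC)cc(OCOC)c(CC=C(C)C)c3O2)c1 | intermediate
23 | (2S)-5,7-bis(methoxymethoxy)-2-[2-(methoxymethoxy)-5-(2-methylbut-3-en-2-yl)phenyl]-8-(3-methylbut-2-enyl)-2,3-dihydro-4H-chromen-4-one | C=CC(C)(C)c1ccc(OCOC)c([C@@H]2CC(=O)c3c(OCOC)cc(OCOC)c(CC=C(C)C)c3O2)c1 | intermediate
24 | (2S)-5,7-dihydroxy-2-[2-hydroxy-5-(2-methylbut-3-en-2-yl)phenyl]-8-(3-methylbut-2-enyl)-2,3-dihydro-4H-chromen-4-one | C=CC(C)(C)c1ccc(O)c([C@@H]2CC(=O)c3c(O)cc(O)c(CC=C(C)C)c3O2)c1 | target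

## Step count and risks

Total step count: 14 (ring A branch 5 steps, ring B branch 6 steps, 3 steps after convergence).
Longest linear sequence: 9 steps (steps 6 to 11, then 12 to 14, from 8 to 24).

Steps most likely to fail:

**1. Step 13 (setting C2).** Hydride transfer to the electron-rich, doubly flanked C2 of the 4-pyranone may be slow or incomplete. The ketone may be released early and reduced at C4, the terminal vinyl group may be hydrocuprated, or the two faces of C2=C3 may be poorly distinguished.
Fallback: this sets out from 21. Conjugate reduction with Li[(s-Bu)3BH] in THF at −78 °C should give the lithium enolate F1, which aqueous NH4Cl protonates to the racemic tris-MOM flavanone F2. F2 is then resolved kinetically by asymmetric transfer hydrogenation with RuCl(p-cymene)[(R,R)-TsDPEN] and HCO2H/Et3N in EtOAc at rt. The (2R)-ketone should be reduced to the cis-(2R,4R)-flavan-4-ol F3, while the (2S)-ketone is left behind and recovered (at most half of the material). The fallback comes back to the route at 23.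

**2. Step 12 (key step).** Alkynylation may outrun CO insertion, so that the coupled ortho-alkynylphenol closes to a benzofuran. The ynone may close in the 5-exo mode. Oxidative addition into the hindered, electron-rich C–I bond may be slow enough for the catalyst to decay.
Fallback: this sets out from 7. Acetylation (Ac2O, pyridine, DMAP) should give 2-iodo-3,5-bis(methoxymethoxy)-6-(3-methylbut-2-enyl)phenyl acetate F4. With the phenol masked, a carbonylative Sonogashira coupling with 18 (PdCl2(PPh3)2, Et3N, CO, THF) cannot lead to a benzofuran and should stop at the isolable ynone acetate F5. Treatment of F5 with Et2NH in EtOH then cleaves the acetate by aminolysis and closes ring C through 19 and 20. The fallback comes back to the route at 21.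

**3. Step 14 (final unmasking).** The configuration at C2 may erode through reversible acid-promoted opening of ring C, helped by the ring B ortho-hydroxyl once it is free. The C7 hydroxyl may also add to the prenyl double bond under acid.
Fallback: this sets out from 21 and moves the acid step ahead of the stereocentre. Methanolic HCl on the flavone, which has no stereocentre to lose and whose C7 hydroxyl is a weak nucleophile, should give the trihydroxyflavone F6. Silylation (TBSOTf, 2,6-lutidine, CH2Cl2) gives the tris-TBS flavone F7. The copper hydride reduction of step 13 then gives the silyl enol ether F8 and, after buffered hydrolysis, the (2S)-tris-TBS flavanone F9. HF·pyridine in pyridine/THF at 0 °C removes the silyl groups without acid or base strong enough to open ring C. The fallback comes back to the route at 24.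

## Further compounds

F1 | step 13 | lithium enolate of racemic flavanone F2 (racemic at C2) | C=CC(C)(C)c1ccc(OCOC)c(C2C=C(O[Li])c3c(OCOC)cc(OCOC)c(CC=C(C)C)c3O2)c1
F2 | step 13 | racemic 5,7-bis(methoxymethoxy)-2-[2-(methoxymethoxy)-5-(2-methylbut-3-en-2-yl)phenyl]-8-(3-methylbut-2-enyl)-2,3-dihydro-4H-chromen-4-one | C=CC(C)(C)c1ccc(OCOC)c(C2CC(=O)c3c(OCOC)cc(OCOC)c(CC=C(C)C)c3O2)c1
F3 | step 13 | (2R,4R)-5,7-bis(methoxymethoxy)-2-[2-(methoxymethoxy)-5-(2-methylbut-3-en-2-yl)phenyl]-8-(3-methylbut-2-enyl)-3,4-dihydro-2H-chromen-4-ol (2,4-cis) | C=CC(C)(C)c1ccc(OCOC)c([C@H]2C[C@@H](O)c3c(OCOC)cc(OCOC)c(CC=C(C)C)c3O2)c1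
F4 | step 12 | 2-iodo-3,5-bis(methoxymethoxy)-6-(3-methylbut-2-enyl)phenyl acetate | CC(=O)Oc1c(I)c(OCOC)cc(OCOC)c1CC=C(C)C
F5 | step 12 | 2-{3-[2-(methoxymethoxy)-5-(2-methylbut-3-en-2-yl)phenyl]prop-2-ynoyl}-3,5-bis(methoxymethoxy)-6-(3-methylbut-2-enyl)phenyl acetate | C=CC(C)(C)c1ccc(OCOC)c(C#CC(=O)c2c(OC(C)=O)c(CC=C(C)C)c(OCOC)cc2OCOC)c1
F6 | step 14 | 5,7-dihydroxy-2-[2-hydroxy-5-(2-methylbut-3-en-2-yl)phenyl]-8-(3-methylbut-2-enyl)-4H-chromen-4-one | C=CC(C)(C)c1ccc(O)c(-c2cc(=O)c3c(O)cc(O)c(CC=C(C)C)c3o2)c1
F7 | step 14 | 5,7-bis(tert-butyldimethylsilyloxy)-2-[2-(tert-butyldimethylsilyloxy)-5-(2-methylbut-3-en-2-yl)phenyl]-8-(3-methylbut-2-enyl)-4H-chromen-4-one | C=CC(C)(C)c1ccc(O[Si](C)(C)C(C)(C)C)c(-c2cc(=O)c3c(O[Si](C)(C)C(C)(C)C)cc(O[Si](C)(C)C(C)(C)C)c(CC=C(C)C)c3o2)c1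
F8 | step 14 | (2S)-4-{[diethoxy(methyl)silyl]oxy}-5,7-bis(tert-butyldimethylsilyloxy)-2-[2-(tert-butyldimethylsilyloxy)-5-(2-methylbut-3-en-2-yl)phenyl]-8-(3-methylbut-2-enyl)-2H-chromene | C=CC(C)(C)c1ccc(O[Si](C)(C)C(C)(C)C)c([C@@H]2C=C(O[Si](C)(OCC)OCC)c3c(O[Si](C)(C)C(C)(C)C)cc(O[Si](C)(C)C(C)(C)C)c(CC=C(C)C)c3O2)c1
F9 | step 14 | (2S)-5,7-bis(tert-butyldimethylsilyloxy)-2-[2-(tert-butyldimethylsilyloxy)-5-(2-methylbut-3-en-2-yl)phenyl]-8-(3-methylbut-2-enyl)-2,3-dihydro-4H-chromen-4-one | C=CC(C)(C)c1ccc(O[Si](C)(C)C(C)(C)C)c([C@@H]2CC(=O)c3c(O[Si](C)(C)C(C)(C)C)cc(O[Si](C)(C)C(C)(C)C)c(CC=C(C)C)c3O2)c1
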